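**Retrosynthetic overview**

1. Endgame (germacrane locants): the C1/C10 oxirane comes from the (E)-C1=C10 olefin, the angelate from C8–OH, the exocyclic C11=C13 from the saturated lactone, the C6–O/C12 lactone from a C6,C12-diol, and C8–OH from a C8–Si bond.
2. Feature: the carbocycle C1–C10 is a cyclodec-5-enone in disguise. C6 carries the oxygen, the C1=C10 olefin sits five ring atoms away, C7 is the enolate carbon and C8 the carbon next to it. An anionic oxy-Cope shift therefore forms C8–C9 and cleaves C6–C1 of a trans-1,2-dialkenylcyclohexanol (21).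
3. Repair of C7 and C8: C7 carries its two-carbon arm (a vinyl group) and C8 a benzyldimethylsilyl group before the shift. The enolate is then tetrasubstituted and cannot turn through the ring, so H-7 arrives last from outside; benzyl on silicon lets C8–Si be oxidised by fluoride/H2O2 without touching the C1=C10 olefin.
4. 21 comes from ketone 13 by alkynylation and alkoxide-directed anti-carbomagnesiation. 13 comes from (R)-carvone via trans-carveol, epoxide/selenide/oxidative transposition (ketone beside the isopropenyl carbon), then enone epoxidation and reductive opening (trans C3/C4 diol).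
5. Ring order: cyclohexane (from carvone), ten-membered carbocycle (step 14), γ-lactone (step 17), oxirane (step 24).

Key step: step 14

Assumption: germacrane locants are used for all ten-membered compounds (C1/C10 oxirane, C3 and C4 carbinols, C6 lactone carbinol, C8 angelate carbinol, C11–C13 lactone arm), and α/β refer to the usual drawing with H-7 α.

**Route**

Step 1
Reactants: 1 (R)-carvone
Product: 2 (1R,5R)-cis-carveol
Conditions: NaBH4, CeCl3·7H2O, MeOH, 0 °C
Reagents that add atoms: none
Why: Luche 1,2-reduction of the enone should deliver hydride axially and give the pseudo-equatorial alcohol cis to the isopropenyl group.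

Step 2
Reactants: 2 (1R,5R)-cis-carveol
Product: 3 (1S,5R)-trans-carveyl 4-nitrobenzoate
Conditions: PPh3, DIAD, 4-O2NC6H4CO2H, THF, 0 °C → rt
Reagents that add atoms: 4-nitrobenzoic acid OC(=O)c1ccc(cc1)[N+](=O)[O-]
Why: Mitsunobu esterification displaces the oxyphosphonium group by SN2 and inverts the carbinol, which puts oxygen trans to isopropenyl and sets the future C3 configuration.

Step 3
Reactants: 3 (1S,5R)-trans-carveyl 4-nitrobenzoate
Product: 4 (1S,5R)-trans-carveol
Conditions: K2CO3, MeOH, rt
Reagents that add atoms: none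
Why: Methanolysis of the activated benzoate proceeds at the acyl carbon and leaves the carbinol configuration untouched.

Step 4
Reactants: 4 (1S,5R)-trans-carveol
Product: 5 (4R,6S)-6-(methoxymethoxy)-1-methyl-4-(prop-1-en-2-yl)cyclohex-1-ene
Conditions: MeOCH2Cl, iPr2NEt, CH2Cl2, 0 °C → rt
Reagents that add atoms: chloromethyl methyl ether COCCl
Why: Standard O-alkylation of a secondary alcohol gives the base-stable MOM ether needed for the organometallic and KH steps.

Step 5
Reactants: 5 MOM ether of trans-carveol
Product: 6 ring epoxide of 5 with the oxirane anti to OMOM and syn to isopropenyl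
Conditions: mCPBA, NaHCO3, CH2Cl2, 0 °C
Reagents that add atoms: 3-chloroperoxybenzoic acid OOC(=O)c1cccc(Cl)c1
Why: Prilezhaev epoxidation should take the trisubstituted ring olefin before the 1,1-disubstituted one and approach anti to the pseudoaxial OMOM group; any syn epoxide converges in step 7.

Step 6
Reactants: 6 epoxide
Product: 9 6-(methoxymethoxy)-1-methyl-4-(prop-1-en-2-yl)cyclohex-2-en-1-ol (tertiary OH cis to isopropenyl), via hydroxy selenide 7 (not isolated), via selenoxide 8 (not isolated)
Conditions: (PhSe)2, NaBH4, EtOH, 80 °C; then 30% H2O2, pyridine, THF, 0 °C → rt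
Reagents that add atoms: none
Why: Benzeneselenolate opens the oxirane at the secondary carbon in trans-diaxial fashion (Fürst–Plattner), and selenoxide syn-elimination can only go away from the fully substituted carbinol carbon, which gives the tertiary allylic alcohol.

Step 7
Reactants: 9 tertiary allylic alcohol
Product: 10 (4S,6R)-4-(methoxymethoxy)-3-methyl-6-(prop-1-en-2-yl)cyclohex-2-en-1-one
Conditions: [C5H5NH][CrO3Cl], 4 Å molecular sieves, CH2Cl2, rt
Reagents that add atoms: pyridinium chlorochromate [O-][Cr](=O)(=O)Cl.c1cc[nH+]cc1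
Why: Babler–Dauben oxidative transposition (chromate ester, [3,3] shift, oxidation) moves the oxygen to the carbon beside the isopropenyl-bearing carbon and gives the enone, erasing the carbinol centre so both epimers of 9 converge.

Step 8
Reactants: 10 enone
Product: 11 2,3-epoxide of 10 with the oxirane anti to OMOM and syn to isopropenyl
Conditions: 30% H2O2, NaOH (0.2 equiv), MeOH, −10 → 0 °C
Reagents that add atoms: hydrogen peroxide OO
Why: Weitz–Scheffer epoxidation should add hydroperoxide to the β-carbon anti to the adjacent pseudoaxial OMOM group, which fixes the tertiary C–O bond (future C4) trans to the C3 oxygen.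

Step 9
Reactants: 11 epoxy ketone
Product: 12 (2R,4S,5S)-5-hydroxy-4-(methoxymethoxy)-5-methyl-2-(prop-1-en-2-yl)cyclohexan-1-one
Conditions: SmI2, THF–MeOH, −90 °C
Reagents that add atoms: none
Why: Ketyl formation and cleavage of the α C–O bond is the known reductive opening of α,β-epoxy ketones to β-hydroxy ketones, and it leaves the β C–O bond and its configuration intact.

Step 10
Reactants: 12 β-hydroxy ketone
Product: 13 (2R,4S,5S)-4,5-bis(methoxymethoxy)-5-methyl-2-(prop-1-en-2-yl)cyclohexan-1-one
Conditions: MeOCH2Cl, iPr2NEt, NaI, ClCH2CH2Cl, 50 °C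
Reagents that add atoms: chloromethyl methyl ether COCCl
Why: Iodide-assisted MOM protection of the tertiary alcohol with a hindered amine base should outrun β-elimination and retro-aldol cleavage, which need an enolate or alkoxide.

Step 11
Reactants: 14 benzylchlorodimethylsilane, 15 ethynylmagnesium bromide
Product: 16 benzyl(ethynyl)dimethylsilane
Conditions: THF, 0 °C → rt
Reagents that add atoms: none
Why: Substitution of chloride at silicon by an alkynyl Grignard reagent is the standard preparation of alkynylsilanes.

Step 12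
Reactants: 13 bis-MOM ketone, 16 benzyl(ethynyl)dimethylsilane
Product: 18 (1R,2R,4S,5S)-1-[(benzyldimethylsilyl)ethynyl]-4,5-bis(methoxymethoxy)-5-methyl-2-(prop-1-en-2-yl)cyclohexan-1-ol, via lithium acetylide 17 (not isolated)
Conditions: n-BuLi, THF, −78 °C; then 13, −78 °C; aq NH4Cl
Reagents that add atoms: none
Why: The weakly basic acetylide adds to the ketone along the equatorial trajectory, because the axial one is blocked by the axial OMOM group on the β-carbon; the alkynyl group ends trans to the isopropenyl group and the hydroxyl axial.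

Step 13
Reactants: 18 propargylic alcohol, 19 vinylmagnesium chloride
Product: 21 (1R,2R,4S,5S)-1-[(1E)-1-(benzyldimethylsilyl)buta-1,3-dien-2-yl]-4,5-bis(methoxymethoxy)-5-methyl-2-(prop-1-en-2-yl)cyclohexan-1-ol, via magnesium chelate 20 (not isolated)
Conditions: 19 (4 equiv), CuI (10 mol %), THF–toluene, 0 → 60 °C; aq NH4Cl, 0 °C
Reagents that add atoms: none
Why: Alkoxide-directed anti-carbomagnesiation of a propargylic alcohol delivers vinyl to the alkyne carbon next to the carbinol and leaves magnesium on the silyl-bearing carbon in a five-membered chelate, so protonation gives silicon trans to the carbinol carbon and cis to the new vinyl group.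

Step 14
Reactants: 21 dienyl isopropenyl cyclohexanol
Product: 24 (E)-cyclodec-1(10)-en-6-one with 7β-vinyl (H-7 α) 8β-benzyldimethylsilyl and 3β/4α-bis(methoxymethoxy) groups, via potassium alkoxide 22 (not isolated), via potassium dienolate 23 (not isolated)
Conditions: KH, 18-crown-6, THF, 0 °C → rt; cannulated into AcOH–THF at −78 °C
Reagents that add atoms: none
Why: KH with 18-crown-6 gives the naked alkoxide 22, whose [3,3] shift is the anionic oxy-Cope rearrangement known to turn trans-1,2-dialkenylcyclohexanols into (E)-cyclodec-5-enones at or below room temperature. Both alkenyl groups are equatorial, so the chair transition state is trans-decalin-like; it forms C8–C9 and cleaves the ring bond C6–C1, so the ten-membered ring arises by ring expansion through bond cleavage and not by end-to-end closure, and no high dilution is needed. The E geometry of C7=C8 places silicon equatorial and fixes C8 (8β), and the equatorial C2 ends trans to C9, which gives the (E)-C1=C10 olefin. Enolate 23 is tetrasubstituted at C6=C7, and neither its O–K end nor the vinyl group can swing through the ring, so the face turned outward by the chair is kept and kinetic α-protonation from that face delivers H-7 α, with the C7 arm cis to the C8 silicon. Silicon is trans to oxygen across C7=C8, which rules out 1,4-silyl migration to the alkoxide, and a β-silyl enolate cannot eliminate as a β-alkoxy enolate would. The step needs α- over γ-protonation of the dienolate and no proton transfer to C5, and the cold inverse quench into acetic acid is chosen to secure both.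

Step 15
Reactants: 24 cyclodecenone
Product: 25 6α-alcohol of 24
Conditions: NaBH4, CeCl3·7H2O, MeOH–THF, −78 → −40 °C
Reagents that add atoms: none
Why: Hydride should attack the carbonyl from the outside of the ring while its oxygen stays on the α-face eclipsing C7–H, which gives the 6α-alcohol trans to the C7 arm; the non-basic Luche conditions avoid enolisation at C7 and C5.

Step 16
Reactants: 25 homoallylic alcohol
Product: 26 C6,C12-diol (7β-(2-hydroxyethyl) group)
Conditions: 9-BBN, THF, 0 °C → rt; then 30% H2O2, NaOH (aq), 0 °C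
Reagents that add atoms: hydrogen peroxide OO
Why: 9-BBN hydroborates the monosubstituted vinyl group at its terminus far faster than the trisubstituted ring olefin, and oxidation gives the primary alcohol at C12.

Step 17
Reactants: 26 diol
Product: 28 trans-fused 6α,12-lactone carrying the 8β-silyl group, via lactol 27 (not isolated)
Conditions: TEMPO (cat.), PhI(OAc)2, CH2Cl2, rt
Reagents that add atoms: none
Why: The oxoammonium oxidant takes the primary alcohol to the aldehyde, the C6 hydroxyl closes the five-membered lactol, and a second oxidation gives the γ-lactone, closing it on C6 while C8 is still masked as silicon.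

Step 18
Reactants: 28 silyl lactone
Product: 30 8β-hydroxy lactone, via fluorosilane 29 (not isolated)
Conditions: Bu4NF, THF, 0 °C → rt; then KHCO3, 30% H2O2, MeOH, rt
Reagents that add atoms: hydrogen peroxide OO
Why: Fluoride cleaves the benzyl–silicon bond, and Tamao–Fleming oxidation of the resulting fluorosilane converts C8–Si into C8–OH with retention under conditions that spare the C1=C10 olefin and the lactone.

Step 19
Reactants: 30 8β-hydroxy lactone
Product: 31 8-O-triethylsilyl ether of 30
Conditions: Et3SiCl, imidazole, DMF, 0 °C → rt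
Reagents that add atoms: chlorotriethylsilane CC[Si](Cl)(CC)CC
Why: Silylation masks the C8 hydroxyl so that no C8 alkoxide can attack the lactone carbonyl during the enolate step.

Step 20
Reactants: 31 silyl ether lactone
Product: 34 α-methylene lactone (C11=C13) with the 8-O-triethylsilyl group, via Mannich base 32 (not isolated), via ammonium iodide 33 (not isolated)
Conditions: LiN(iPr)2, THF, −78 °C; [Me2N=CH2]I, −78 °C → rt; MeI, MeOH, rt; NaHCO3 (aq), CH2Cl2
Reagents that add atoms: N,N-dimethylmethyleneiminium iodide C=[N+](C)C.[I-]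
Why: Eschenmoser methylenation: the lactone enolate is aminomethylated at C11, and quaternisation followed by mild base eliminates trimethylamine to give the exocyclic methylene.

Step 21
Reactants: 34 silyl ether
Product: 35 8β-hydroxy α-methylene lactone
Conditions: HF·pyridine, pyridine, THF, 0 °C
Reagents that add atoms: none
Why: Buffered HF·pyridine removes the triethylsilyl ether without base, so the free C8 hydroxyl is not exposed to conditions that promote translactonisation or conjugate addition.

Step 22
Reactants: 35 C8 alcohol, 36 angelic acid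
Product: 37 8-O-angelate with both MOM ethers in place
Conditions: 36, 2,4,6-Cl3C6H2COCl, Et3N, toluene, rt; then 35, 80 °C
Reagents that add atoms: none
Why: Yamaguchi-type mixed-anhydride acylation without a nucleophilic catalyst is the established way to make angelates without Z-to-E isomerisation to the tiglate.

Step 23
Reactants: 37 bis-MOM angelate
Product: 39 3β,4α-diol with the C1=C10 olefin intact, via bromomethyl ether 38 (not isolated)
Conditions: Me2BBr, CH2Cl2, −78 °C; then NaHCO3 (aq)–THF, −78 → 0 °C
Reagents that add atoms: none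
Why: The bromoborane cleaves the CH2–OMe bond of each MOM group at low temperature, and bicarbonate hydrolysis of the bromomethyl ethers frees the secondary and tertiary alcohols without protic acid reaching the olefin, the esters or the tertiary C4–O bond.

Step 24
Reactants: 39 diol
Product: 40 argophyllin A
Conditions: mCPBA, NaHCO3, CH2Cl2, 0 °C
Reagents that add atoms: 3-chloroperoxybenzoic acid OOC(=O)c1cccc(Cl)c1
Why: The C1=C10 olefin is the only electron-rich double bond; Prilezhaev epoxidation from outside the lactone-bridged ring, on the rotamer that holds C14 on the β-face and is within hydrogen-bonding reach of the 3β-hydroxyl, should give the 1β,10α-oxide (C1 R, C10 R).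

**Compound list**

1 | (R)-carvone | CC1=CC[C@H](CC1=O)C(C)=C | starting material
2 | (1R,5R)-cis-carveol | CC1=CC[C@H](C[C@H]1O)C(C)=C | intermediate
3 | (1S,5R)-trans-carveyl 4-nitrobenzoate | CC1=CC[C@H](C[C@@H]1OC(=O)c1ccc(cc1)[N+](=O)[O-])C(C)=C | intermediate
4 | (1S,5R)-trans-carveol | CC1=CC[C@H](C[C@@H]1O)C(C)=C | intermediate
5 | (4R,6S)-6-(methoxymethoxy)-1-methyl-4-(prop-1-en-2-yl)cyclohex-1-ene | CC1=CC[C@H](C[C@@H]1OCOC)C(C)=C | intermediate
6 | ring epoxide of 5, oxirane anti to OMOM and syn to isopropenyl | C[C@]12O[C@H]1C[C@H](C[C@@H]2OCOC)C(C)=C | intermediate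
7 | hydroxy selenide, tertiary OH syn to isopropenyl, PhSe anti to OH | C[C@]1(O)[C@H]([Se]c2ccccc2)C[C@H](C[C@@H]1OCOC)C(C)=C | intermediate (not isolated)
8 | selenoxide of 7 | C[C@]1(O)[C@H]([Se](=O)c2ccccc2)C[C@H](C[C@@H]1OCOC)C(C)=C | intermediate (not isolated)
9 | 6-(methoxymethoxy)-1-methyl-4-(prop-1-en-2-yl)cyclohex-2-en-1-ol, OH cis to isopropenyl and trans to OMOM | C[C@]1(O)C=C[C@H](C[C@@H]1OCOC)C(C)=C | intermediate
10 | (4S,6R)-4-(methoxymethoxy)-3-methyl-6-(prop-1-en-2-yl)cyclohex-2-en-1-one | O=C1C=C(C)[C@@H](OCOC)C[C@@H]1C(C)=C | intermediate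
11 | 2,3-epoxide of 10, oxirane anti to OMOM and syn to isopropenyl | O=C1[C@@H]2O[C@]2(C)[C@@H](OCOC)C[C@@H]1C(C)=C | intermediate
12 | (2R,4S,5S)-5-hydroxy-4-(methoxymethoxy)-5-methyl-2-(prop-1-en-2-yl)cyclohexan-1-one | O=C1C[C@](C)(O)[C@@H](OCOC)C[C@@H]1C(C)=C | intermediate
13 | (2R,4S,5S)-4,5-bis(methoxymethoxy)-5-methyl-2-(prop-1-en-2-yl)cyclohexan-1-one | O=C1C[C@](C)(OCOC)[C@@H](OCOC)C[C@@H]1C(C)=C | intermediate
14 | benzylchlorodimethylsilane | C[Si](C)(Cl)Cc1ccccc1 | starting material
15 | ethynylmagnesium bromide | C#C[Mg]Br | starting material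
16 | benzyl(ethynyl)dimethylsilane | C#C[Si](C)(C)Cc1ccccc1 | intermediate
17 | lithium acetylide of 16 | [Li]C#C[Si](C)(C)Cc1ccccc1 | intermediate (not isolated)
18 | (1R,2R,4S,5S)-1-[(benzyldimethylsilyl)ethynyl]-4,5-bis(methoxymethoxy)-5-methyl-2-(prop-1-en-2-yl)cyclohexan-1-ol | O[C@]1(C#C[Si](C)(C)Cc2ccccc2)C[C@](C)(OCOC)[C@@H](OCOC)C[C@@H]1C(C)=C | intermediate
19 | vinylmagnesium chloride | C=C[Mg]Cl | starting material
20 | five-membered magnesium chelate (O–Mg–C8, vinyl on C7) | C=CC1=C([Si](C)(C)Cc2ccccc2)[Mg]O[C@@]13C[C@](C)(OCOC)[C@@H](OCOC)C[C@@H]3C(C)=C | intermediate (not isolated)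
21 | (1R,2R,4S,5S)-1-[(1E)-1-(benzyldimethylsilyl)buta-1,3-dien-2-yl]-4,5-bis(methoxymethoxy)-5-methyl-2-(prop-1-en-2-yl)cyclohexan-1-ol | O[C@]1(/C(C=C)=C/[Si](C)(C)Cc2ccccc2)C[C@](C)(OCOC)[C@@H](OCOC)C[C@@H]1C(C)=C | intermediate (key-step precursor)
22 | potassium alkoxide of 21 | [K+].[O-][C@]1(/C(C=C)=C/[Si](C)(C)Cc2ccccc2)C[C@](C)(OCOC)[C@@H](OCOC)C[C@@H]1C(C)=C | intermediate (not isolated)
23 | potassium dienolate of 24 (C6=C7 enolate, O cis to C8) | [K+].[O-]/C1=C(/C=C)[C@H]([Si](C)(C)Cc2ccccc2)C/C(C)=C/C[C@H](OCOC)[C@@](C)(OCOC)C1 | intermediate (not isolated)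
24 | (E)-3-(benzyldimethylsilyl)-2-ethenyl-8,9-bis(methoxymethoxy)-5,9-dimethylcyclodec-5-en-1-one; target locants: 6-oxo, 7β-vinyl (H-7 α), 8β-silyl, 3β,4α-bis-OMOM, (E)-1(10)-ene | O=C1C[C@](C)(OCOC)[C@@H](OCOC)C/C=C(C)/C[C@@H]([Si](C)(C)Cc2ccccc2)[C@H]1C=C | intermediate (key-step product)
25 | 6α-alcohol of 24 | O[C@@H]1C[C@](C)(OCOC)[C@@H](OCOC)C/C=C(C)/C[C@@H]([Si](C)(C)Cc2ccccc2)[C@H]1C=C | intermediate
26 | C6,C12-diol (7β-(2-hydroxyethyl)) | O[C@@H]1C[C@](C)(OCOC)[C@@H](OCOC)C/C=C(C)/C[C@@H]([Si](C)(C)Cc2ccccc2)[C@H]1CCO | intermediate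
27 | lactol (C12 hemiacetal on O6) | OC1O[C@@H]2C[C@](C)(OCOC)[C@@H](OCOC)C/C=C(C)/C[C@@H]([Si](C)(C)Cc3ccccc3)[C@H]2C1 | intermediate (not isolated)
28 | trans-fused 6α,12-lactone, 8β-benzyldimethylsilyl, 3β,4α-bis-OMOM | O=C1O[C@@H]2C[C@](C)(OCOC)[C@@H](OCOC)C/C=C(C)/C[C@@H]([Si](C)(C)Cc3ccccc3)[C@H]2C1 | intermediate
29 | 8β-(fluorodimethylsilyl) lactone | O=C1O[C@@H]2C[C@](C)(OCOC)[C@@H](OCOC)C/C=C(C)/C[C@@H]([Si](C)(C)F)[C@H]2C1 | intermediate (not isolated)
30 | 8β-hydroxy lactone | O=C1O[C@@H]2C[C@](C)(OCOC)[C@@H](OCOC)C/C=C(C)/C[C@@H](O)[C@H]2C1 | intermediate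
31 | 8-O-triethylsilyl ether of 30 | O=C1O[C@@H]2C[C@](C)(OCOC)[C@@H](OCOC)C/C=C(C)/C[C@@H](O[Si](CC)(CC)CC)[C@H]2C1 | intermediate
32 | C11 (dimethylamino)methyl lactone (C11 epimers) | CN(C)CC1C(=O)O[C@@H]2C[C@](C)(OCOC)[C@@H](OCOC)C/C=C(C)/C[C@@H](O[Si](CC)(CC)CC)[C@@H]12 | intermediate (not isolated)
33 | trimethylammonium iodide of 32 | [I-].C[N+](C)(C)CC1C(=O)O[C@@H]2C[C@](C)(OCOC)[C@@H](OCOC)C/C=C(C)/C[C@@H](O[Si](CC)(CC)CC)[C@@H]12 | intermediate (not isolated)
34 | α-methylene lactone, 8-O-triethylsilyl | C=C1C(=O)O[C@@H]2C[C@](C)(OCOC)[C@@H](OCOC)C/C=C(C)/C[C@@H](O[Si](CC)(CC)CC)[C@@H]12 | intermediate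
35 | 8β-hydroxy α-methylene lactone | C=C1C(=O)O[C@@H]2C[C@](C)(OCOC)[C@@H](OCOC)C/C=C(C)/C[C@@H](O)[C@@H]12 | intermediate
36 | angelic acid, (Z)-2-methylbut-2-enoic acid | C/C=C(/C)C(O)=O | starting material
37 | 8-O-angelate, 3β,4α-bis-OMOM | C=C1C(=O)O[C@@H]2C[C@](C)(OCOC)[C@@H](OCOC)C/C=C(C)/C[C@@H](OC(=O)/C(C)=C\C)[C@@H]12 | intermediate
38 | 3,4-bis(bromomethyl) ether of 39 | C=C1C(=O)O[C@@H]2C[C@](C)(OCBr)[C@@H](OCBr)C/C=C(C)/C[C@@H](OC(=O)/C(C)=C\C)[C@@H]12 | intermediate (not isolated)
39 | 1(10)-ene precursor of the target (3β,4α-diol) | C=C1C(=O)O[C@@H]2C[C@](C)(O)[C@@H](O)C/C=C(C)/C[C@@H](OC(=O)/C(C)=C\C)[C@@H]12 | intermediate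
40 | argophyllin A | C=C1C(=O)O[C@@H]2C[C@](C)(O)[C@@H](O)C[C@H]3O[C@]3(C)C[C@@H](OC(=O)/C(C)=C\C)[C@@H]12 | target

**Step count**

Total: 24 steps. Longest linear sequence: 23 steps (steps 1–10 and 12–24, from (R)-carvone).

**Three steps most likely to fail**

Step 14. The dienolate may be protonated on oxygen or at the γ-carbon, or the α-vinyl ketone may slip into conjugation before it is reduced, so that the C7 configuration written by the chair is lost. Slow cleavage of the benzyl–silicon bond by the naked alkoxide would be a second drain. The fallback sets out from 21 and comes back at 26. The rearrangement is run as before, but the dienolate is captured on oxygen with t-BuMe2SiCl to give the tert-butyldimethylsilyl dienol ether F1. 9-BBN followed by H2O2/NaOH then converts the vinyl group into the primary alcohol of enol ether F2 while C7 is still trigonal and locked. HF·pyridine at −40 °C protonates this simple enol ether from the outer face to give the hydroxy ketone F3 (which may rest as its cyclic hemiketal). NaBH4/CeCl3 reduces F3 to 26.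

Step 13. The vinyl Grignard reagent may fail to add to the hindered, alkoxide-bound alkyne, add with the wrong regiochemistry, or cleave the alkynylsilane. The fallback sets out from 13 and comes back at 21. Ketone 13 is ethynylated with 15 to the ethynyl carbinol F4. Pd(PPh3)4-catalysed syn-silylstannation with benzyldimethyl(trimethylstannyl)silane F5 (made from 14 and Me3SnLi) puts silicon on the terminal carbon and tin on the inner one, giving the (Z)-1-silyl-2-stannyl alkene F6. Stille coupling with vinyl bromide (Pd2(dba)3, AsPh3, CuI) replaces tin by vinyl with retention and gives 21.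

Step 24. The peracid may attack the other olefin face, because the face offered depends on which rotamer of the C1=C10 olefin reacts (H-1 can swing through the ring), and this preference cannot be fixed by argument alone. The fallback sets out from 39 and comes back at 40. It is a ketone-catalysed dioxirane epoxidation of Shi type (fructose-derived ketone or its enantiomer, KHSO5, K2CO3 buffer, MeCN–CH2(OMe)2–H2O, 0 °C). Here the chiral dioxirane, not the ring, selects the face among the interconverting rotamers (Curtin–Hammett). It makes no new compound (F0).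

**Further compounds**

F1 | step 14 | tert-butyldimethylsilyl dienol ether of 24 (O-silylated 23) | CC(C)(C)[Si](C)(C)O/C1=C(/C=C)[C@H]([Si](C)(C)Cc2ccccc2)C/C(C)=C/C[C@H](OCOC)[C@@](C)(OCOC)C1
F2 | step 14 | silyl enol ether with C7 2-hydroxyethyl arm | CC(C)(C)[Si](C)(C)O/C1=C(/CCO)[C@H]([Si](C)(C)Cc2ccccc2)C/C(C)=C/C[C@H](OCOC)[C@@](C)(OCOC)C1
F3 | step 14 | 6-oxo-7β-(2-hydroxyethyl) ketone (H-7 α) | O=C1C[C@](C)(OCOC)[C@@H](OCOC)C/C=C(C)/C[C@@H]([Si](C)(C)Cc2ccccc2)[C@H]1CCO
F4 | step 13 | (1R,2R,4S,5S)-1-ethynyl-4,5-bis(methoxymethoxy)-5-methyl-2-(prop-1-en-2-yl)cyclohexan-1-ol | O[C@]1(C#C)C[C@](C)(OCOC)[C@@H](OCOC)C[C@@H]1C(C)=C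
F5 | step 13 | benzyldimethyl(trimethylstannyl)silane | C[Sn](C)(C)[Si](C)(C)Cc1ccccc1
F6 | step 13 | (Z)-1-(benzyldimethylsilyl)-2-(trimethylstannyl)vinyl carbinol (Sn on the carbon bonded to the ring) | O[C@]1(/C([Sn](C)(C)C)=C/[Si](C)(C)Cc2ccccc2)C[C@](C)(OCOC)[C@@H](OCOC)C[C@@H]1C(C)=C
F0 | step 24 | none | none
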